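Both halves come from one hub, decarboxycitrinin, and the methylene bridge is made last by o-quinone-methide capture. The hub rests on reading its O2–C1=C8a–C8(=O)–C7=C6–OH strand (citrinin numbering) as a refolded γ-pyrone and C4a as a polyketide ketone. The key step turns a monocyclic 2-(β-mesyloxy-acylethyl)-4-pyrone into the bicyclic quinone methide in one operation. The sequence is amine-triggered pyrone opening, C8a→C4a aldol aromatisation (carbocycle), then dearomatising SN2 closure of the aldehyde oxygen on C3 (pyran ring). Inversion at C3 converts an Evans syn-aldol dyad into the trans-3,4-dimethyl unit. Half of the hub is reduced to the isochroman partner.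

Key step: step 6

Remark: citrinin numbering (C1, O2, C3, C4, C4a, C5–C8, C8a) is used for all intermediates. The quinone methide is written as its 8-oxo-6-hydroxy tautomer, which is assumed to equilibrate freely with the 6-oxo-8-hydroxy form.

Step 1
Reactants: 1 (R)-4-benzyl-3-propanoyl-1,3-oxazolidin-2-one; 2 acetaldehyde
Product: 3 (R)-4-benzyl-3-[(2R,3S)-3-hydroxy-2-methylbutanoyl]-1,3-oxazolidin-2-one
Conditions: n-Bu2BOTf, Et3N, CH2Cl2, −78 → 0 °C; then pH 7 buffer, H2O2, MeOH, 0 °C
Reagents that add atoms: none
Why: Evans boron aldol, in which the Z-boron enolate reacts through a Zimmerman–Traxler chair on the face left open by the (R)-benzyl auxiliary, so C4 (R at this stage) and C3 (S) should be set together as the syn dyad.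

Step 2
Reactants: 3 aldol adduct
Product: 4 (2R,3S)-3-hydroxy-N-methoxy-N,2-dimethylbutanamide
Conditions: MeNH(OMe)·HCl, AlMe3, CH2Cl2, −10 → 23 °C
Reagents that add atoms: N,O-dimethylhydroxylamine hydrochloride, CNOC.Cl
Why: Aluminium-amide transamination of the imide (Weinreb amide formation), assisted by the free β-hydroxyl, should remove the auxiliary without touching C3 or C4.

Step 3
Reactants: 5 (E)-4-methoxybut-3-en-2-one; 6 propanoyl chloride
Product: 8 2-ethyl-4H-pyran-4-one, via methoxyenedione 7 (not isolated)
Conditions: LiHMDS, THF, −78 °C; then TFA, CH2Cl2, 23 °C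
Reagents that add atoms: none
Why: C-acylation of the cross-conjugated lithium enolate, then acid-induced addition–elimination of the enol oxygen on the methoxyvinyl ketone (loss of methanol), is the standard γ-pyrone synthesis and forms no stereocentre.

Step 4
Reactants: 8 2-ethyl-4H-pyran-4-one; 4 Weinreb amide
Product: 9 2-[(4R,5S)-5-hydroxy-4-methyl-3-oxohexan-2-yl]-4H-pyran-4-one (both epimers at the pyrone-bearing carbon C5)
Conditions: LiHMDS, THF, −78 °C (8 metalated, hydroxyl of 4 carried as lithium alkoxide), −78 → −30 °C; AcOH quench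
Reagents that add atoms: none
Why: Lateral (vinylogous) lithiation of the 2-alkyl-4-pyrone and acylation by the Weinreb amide, whose chelate prevents over-addition, joins C5 to C4a; the new C5 centre forms as a mixture that is erased in step 6, and C3 and C4 are untouched.

Step 5
Reactants: 9 hydroxy ketone
Product: 10 (2S,3R)-3-methyl-4-oxo-5-(4-oxo-4H-pyran-2-yl)hexan-2-yl methanesulfonate
Conditions: Ms2O, pyridine, CH2Cl2, 0 °C
Reagents that add atoms: methanesulfonic anhydride, CS(=O)(=O)OS(C)(=O)=O
Why: O-sulfonylation of the secondary alcohol proceeds with retention at C3; the weak base and low temperature keep β-elimination slow, and the pyrone mask leaves no competing enol or hydroxyl.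

Step 6
Reactants: 10 pyrone mesylate
Product: 13 (3R,4S)-6-hydroxy-3,4,5-trimethyl-3,4-dihydroisochromen-8-one (decarboxycitrinin), via enaminone triketone 11 (not isolated), via benzaldehyde mesylate 12 (not isolated)
Conditions: morpholine, AcOH (amine/ammonium buffer), MeCN–H2O 4:1, 23 → 45 °C; pH 4 citrate work-up
Reagents that add atoms: water, O
Why: Proposed new method: morpholine adds to the unsubstituted C6-H of the γ-pyrone (the future C1) and opens the ring to enaminone 11, whose nucleophilic α-carbon C8a attacks the C4a ketone; loss of water, enolisation at C5 and C7 and hydrolysis of the aryl iminium ion give resorcinol aldehyde 12, and its C6 phenolate, a vinylogous formate anion, then displaces the C3 mesylate through the aldehyde oxygen to give 13 (first as the 6-oxo tautomer). The closest known reaction types are ring opening of 4-pyrones and chromones by secondary amines, the biomimetic aldol aromatisation of 2-(2-oxoalkyl)pyrones and β-polyketones to resorcinols, and invertive lactonisation of carboxylates (or carbonyl-oxygen participation) at secondary sulfonates. The carbocycle closes 6-(enolexo)-exo-trig (C8a to C4a) and the dihydropyran closes 6-exo-tet (O to C3). No new stereocentre is created: C3 is inverted by the SN2 step from S to R and C4 is only carried along, so the syn aldol dyad becomes the trans-3,4-dimethyl unit. Mode selectivity is secured by the enaminone, which makes C8a the best carbon nucleophile and masks C1 against the rival C5-to-C1 aldol and against deformylation, by the aromatic sink that only the C8a–C4a mode can reach, and by geometry, since the C6 and C8 oxygens cannot span to C3. The step needs the aldol to outrun E1cB loss of mesylate from the β-mesyloxy ketone, which the weakly basic amine/ammonium buffer favours, and enolisation towards C4 would destroy material as an achiral alkenylarene rather than epimerise it.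

Step 7
Reactants: 13 decarboxycitrinin (one half of the material)
Product: 14 (3R,4S)-3,4,5-trimethyl-3,4-dihydro-1H-isochromene-6,8-diol
Conditions: Et3SiH, TFA, CH2Cl2, 0 °C
Reagents that add atoms: none
Why: Ionic hydrogenation, in which TFA protonates the quinone methide to the C1 oxocarbenium (6,8-dihydroxyisochromenylium) ion, which takes hydride at C1 and rearomatises; C3 and C4 are not involved.

Step 8
Reactants: 14 isochromandiol
Product: 15 (3R,4S)-7-[(dimethylamino)methyl]-3,4,5-trimethyl-3,4-dihydro-1H-isochromene-6,8-diol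
Conditions: aq. CH2O, aq. Me2NH, EtOH, 0 → 23 °C
Reagents that add atoms: formaldehyde, C=O; dimethylamine, CNC
Why: Mannich aminomethylation should occur only at C7, which is flanked by both hydroxyls and is the only unsubstituted ring carbon.

Step 9
Reactants: 15 Mannich base; 13 decarboxycitrinin (second half)
Product: 16 dicitrinone I
Conditions: AcOH, 70 °C
Reagents that add atoms: none
Why: Retro-Mannich loss of dimethylamine gives the o-quinone methide of 15, which is trapped in a Michael addition by C7 of 13, the central carbon of its cyclic vinylogous acid (C5 is blocked and the acid keeps the amine protonated); no stereocentre is touched.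

Compound list
1 | (R)-4-benzyl-3-propanoyl-1,3-oxazolidin-2-one | CCC(=O)N1[C@H](Cc2ccccc2)COC1=O | starting material
2 | acetaldehyde | CC=O | starting material
3 | (R)-4-benzyl-3-[(2R,3S)-3-hydroxy-2-methylbutanoyl]-1,3-oxazolidin-2-one | C[C@H](O)[C@@H](C)C(=O)N1[C@H](Cc2ccccc2)COC1=O | intermediate
4 | (2R,3S)-3-hydroxy-N-methoxy-N,2-dimethylbutanamide | C[C@H](O)[C@@H](C)C(=O)N(C)OC | intermediate
5 | (E)-4-methoxybut-3-en-2-one | CO/C=C/C(C)=O | starting material
6 | propanoyl chloride | CCC(=O)Cl | starting material
7 | (E)-1-methoxyhept-1-ene-3,5-dione | CCC(=O)CC(=O)/C=C/OC | intermediate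
8 | 2-ethyl-4H-pyran-4-one | CCC1=CC(=O)C=CO1 | intermediate
9 | 2-[(4R,5S)-5-hydroxy-4-methyl-3-oxohexan-2-yl]-4H-pyran-4-one | C[C@H](O)[C@@H](C)C(=O)C(C)C1=CC(=O)C=CO1 | intermediate
10 | (2S,3R)-3-methyl-4-oxo-5-(4-oxo-4H-pyran-2-yl)hexan-2-yl methanesulfonate | C[C@H](OS(C)(=O)=O)[C@@H](C)C(=O)C(C)C1=CC(=O)C=CO1 | intermediate
11 | (2S,3R,9E)-3,5-dimethyl-10-(morpholin-4-yl)-4,6,8-trioxodec-9-en-2-yl methanesulfonate | C[C@H](OS(C)(=O)=O)[C@@H](C)C(=O)C(C)C(=O)CC(=O)/C=C/N1CCOCC1 | intermediate
12 | (2S,3S)-3-(2-formyl-3,5-dihydroxy-6-methylphenyl)butan-2-yl methanesulfonate | C[C@H](OS(C)(=O)=O)[C@@H](C)c1c(C)c(O)cc(O)c1C=O | intermediate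
13 | (3R,4S)-6-hydroxy-3,4,5-trimethyl-3,4-dihydroisochromen-8-one (decarboxycitrinin) | CC1=C2C(=CO[C@H](C)[C@H]2C)C(=O)C=C1O | intermediate
14 | (3R,4S)-3,4,5-trimethyl-3,4-dihydro-1H-isochromene-6,8-diol | c1c(O)c(C)c2c(c1O)CO[C@H](C)[C@H]2C | intermediate
15 | (3R,4S)-7-[(dimethylamino)methyl]-3,4,5-trimethyl-3,4-dihydro-1H-isochromene-6,8-diol | CN(C)Cc1c(O)c(C)c2c(c1O)CO[C@H](C)[C@H]2C | intermediate
16 | dicitrinone I | CC1=C2C(=CO[C@H](C)[C@H]2C)C(=O)C(Cc2c(O)c(C)c3c(c2O)CO[C@H](C)[C@H]3C)=C1O | target

Total step count: 9. Longest linear sequence: 8 steps (1, 2, 4, 5, 6, 7, 8, 9).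

Steps most likely to fail

Step 6. Three things may go wrong:
- β-elimination of the mesylate may overtake the slow attack on the hindered C4a ketone.
- The opened chain may fold in another aldol mode.
- The final oxygen alkylation may stall at the aromatic stage.

In the fallback the two ring closures are separated. The pyran is closed through the C3 oxygen onto C1, which calls for the anti dyad. It sets out from pyrone 8 and comes back at 13. Commercial methyl (R)-3-hydroxybutanoate F1 is methylated by Fráter–Seebach alkylation (LDA, MeI) to methyl (2R,3R)-3-hydroxy-2-methylbutanoate F2. This is silylated (TBSCl, imidazole) to methyl (2R,3R)-3-(tert-butyldimethylsilyloxy)-2-methylbutanoate F3, which acylates lithiated 8 to give 2-[(4R,5R)-5-(tert-butyldimethylsilyloxy)-4-methyl-3-oxohexan-2-yl]-4H-pyran-4-one F4. Aqueous barium hydroxide opens the pyrone, and the polyketone aromatises to 6-[(2S,3R)-3-(tert-butyldimethylsilyloxy)butan-2-yl]-2,4-dihydroxy-5-methylbenzaldehyde F5. Aqueous HCl in THF removes the silyl group. The (3R)-alcohol then closes on the aldehyde to the lactol, which loses water to 13.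

Step 4. Ring metalation or conjugate self-addition of the lithiated pyrone may compete. Attack on the alkoxide-bearing amide may be sluggish, and the product alkoxide may undergo retro-aldol cleavage.

The fallback replaces acylation by aldol addition and oxidation. It sets out from 4 and comes back at 9.
- 4 is silylated (TESCl, imidazole) to (2R,3S)-N-methoxy-N,2-dimethyl-3-(triethylsilyloxy)butanamide F6.
- F6 is reduced with DIBAL-H to (2R,3S)-2-methyl-3-(triethylsilyloxy)butanal F7.
- F7 is combined with lithiated 8 in a vinylogous aldol addition to give 2-[(4S,5S)-3-hydroxy-4-methyl-5-(triethylsilyloxy)hexan-2-yl]-4H-pyran-4-one F8.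
- F8 is oxidised with Dess–Martin periodinane to 2-[(4R,5S)-4-methyl-3-oxo-5-(triethylsilyloxy)hexan-2-yl]-4H-pyran-4-one F9.
- F9 is desilylated with HF·pyridine to 9.

Step 9. The o-quinone methide may be captured at oxygen or in a hetero-Diels–Alder sense. The liberated amine may add at C1 of 13, or the quinone methide may degrade on heating in acid.

The fallback reverses the roles in a three-component reductive alkylation. It sets out from 14 and comes back at 16. 14 is formylated at C7 (Vilsmeier–Haack, POCl3, DMF) to (3R,4S)-6,8-dihydroxy-3,4,5-trimethyl-3,4-dihydro-1H-isochromene-7-carbaldehyde F10. Knoevenagel condensation of F10 with 13 (catalytic proline) gives the 7-arylmethylidene-6,8-dione F11, which is reduced in the same flask by conjugate hydride transfer from Hantzsch ester to 16.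

Further compounds
F1 | step 6 | methyl (R)-3-hydroxybutanoate | C[C@@H](O)CC(=O)OC
F2 | step 6 | methyl (2R,3R)-3-hydroxy-2-methylbutanoate | C[C@@H](O)[C@@H](C)C(=O)OC
F3 | step 6 | methyl (2R,3R)-3-(tert-butyldimethylsilyloxy)-2-methylbutanoate | C[C@@H](O[Si](C)(C)C(C)(C)C)[C@@H](C)C(=O)OC
F4 | step 6 | 2-[(4R,5R)-5-(tert-butyldimethylsilyloxy)-4-methyl-3-oxohexan-2-yl]-4H-pyran-4-one | C[C@@H](O[Si](C)(C)C(C)(C)C)[C@@H](C)C(=O)C(C)C1=CC(=O)C=CO1
F5 | step 6 | 6-[(2S,3R)-3-(tert-butyldimethylsilyloxy)butan-2-yl]-2,4-dihydroxy-5-methylbenzaldehyde | C[C@@H](O[Si](C)(C)C(C)(C)C)[C@@H](C)c1c(C)c(O)cc(O)c1C=O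
F6 | step 4 | (2R,3S)-N-methoxy-N,2-dimethyl-3-(triethylsilyloxy)butanamide | C[C@H](O[Si](CC)(CC)CC)[C@@H](C)C(=O)N(C)OC
F7 | step 4 | (2R,3S)-2-methyl-3-(triethylsilyloxy)butanal | C[C@H](O[Si](CC)(CC)CC)[C@@H](C)C=O
F8 | step 4 | 2-[(4S,5S)-3-hydroxy-4-methyl-5-(triethylsilyloxy)hexan-2-yl]-4H-pyran-4-one | C[C@H](O[Si](CC)(CC)CC)[C@@H](C)C(O)C(C)C1=CC(=O)C=CO1
F9 | step 4 | 2-[(4R,5S)-4-methyl-3-oxo-5-(triethylsilyloxy)hexan-2-yl]-4H-pyran-4-one | C[C@H](O[Si](CC)(CC)CC)[C@@H](C)C(=O)C(C)C1=CC(=O)C=CO1
F10 | step 9 | (3R,4S)-6,8-dihydroxy-3,4,5-trimethyl-3,4-dihydro-1H-isochromene-7-carbaldehyde | O=Cc1c(O)c(C)c2c(c1O)CO[C@H](C)[C@H]2C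
F11 | step 9 | 7-arylmethylidene-6,8-dione from 13 and F10 | CC1=C2C(=CO[C@H](C)[C@H]2C)C(=O)C(=Cc2c(O)c(C)c3c(c2O)CO[C@H](C)[C@H]3C)C1=O
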